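**Retrosynthetic overview**
- The target is reached last by acidic fluoride removal of a C1/C3 acetonide and an O5 silyl ether from the fully assembled bis-oxazole.
- The strategy rests on ring A, the oxazole O1–C2–N3–C4–C5 with H on C5, the CH2 link to ring B on C2 and chain carbon C1 on C4. This 2,4-pattern is that of a primary amide condensed with a BrCH2–C(=O) unit, so ring A is cut at O1–C5 and N3–C4 into 2-(oxazol-5-yl)acetamide and the chain bromomethyl ketone.
- The bromomethyl ketone comes from a methyl ketone held in a cis-4,6-disubstituted 2,2-dimethyl-1,3-dioxane, in which C1 is set by base equilibration; O4 is changed from benzyloxymethyl to myristate before bromination.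
- The methyl ketone comes from 1-ethoxyvinyllithium and a 2-deoxy-L-fucose aldehyde, made from 3,4-di-O-acetyl-L-fucal through the 2-deoxy lactone and its Weinreb amide; C3, C4 and C5 come from the sugar.
- Ring order: ring B is bought with the acetic acid, the temporary dioxane forms in step 11, and ring A forms in step 16.

Key step: step 16

Remark on numbering and assumptions: chain atoms are numbered C1 (carbinol on ring A) to C6 (methyl), which are C1–C6 of 2-deoxy-L-fucose; C0 is the ketone carbon added in step 9. C3–C5 keep the L-lyxo configuration throughout. CIP descriptors are given only for the target because they change with the protecting groups. The amide partner is assumed to be made from the commercial acid. TBS = tert-butyldimethylsilyl, BOM = benzyloxymethyl, TIPS = triisopropylsilyl.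

**Route**

Step 1
Reactants: 1 3,4-di-O-acetyl-L-fucal
Product: 2 L-fucal
Conditions: NaOMe (0.1 equiv), MeOH, rt
Reagents that add atoms: none
Why: Zemplén transesterification with catalytic methoxide should remove both acetates as methyl acetate without touching the base-stable enol ether or the three stereocentres.

Step 2
Reactants: 2 L-fucal
Product: 3 3-O-TBS-L-fucal
Conditions: TBSCl (1.05 equiv), imidazole, DMF, −20 → 0 °C
Reagents that add atoms: tert-butyldimethylsilyl chloride, CC(C)(C)[Si](C)(C)Cl
Why: Regioselective silylation, in which the allylic pseudo-equatorial 3-OH of the glycal is far more reactive than the pseudo-axial 4-OH next to the C5 methyl group, should place the bulky silyl group on O3 only.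

Step 3
Reactants: 3 3-O-TBS-L-fucal
Product: 4 4-O-BOM-3-O-TBS-L-fucal
Conditions: BOMCl, iPr2NEt, nBu4NI (cat.), CH2Cl2, 40 °C
Reagents that add atoms: benzyl chloromethyl ether, ClCOCc1ccccc1
Why: Williamson-type alkylation with the reactive α-chloro ether under amine rather than alkoxide conditions should protect the hindered 4-OH as a formaldehyde acetal while avoiding the 1,2-silyl migration from O3 that an alkoxide would invite.

Step 4
Reactants: 4 4-O-BOM-3-O-TBS-L-fucal
Product: 5 4-O-BOM-3-O-TBS-2-deoxy-L-fucopyranose (anomer mixture)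
Conditions: PPh3·HBr (5 mol %), THF–H2O, rt
Reagents that add atoms: water, O
Why: Acid-catalysed Markovnikov hydration of the glycal enol ether through the C1 oxocarbenium ion should give the 2-deoxy lactol, whose anomeric centre is a mixture that is destroyed in the next step.

Step 5
Reactants: 5 4-O-BOM-3-O-TBS-2-deoxy-L-fucopyranose
Product: 6 4-O-BOM-3-O-TBS-2-deoxy-L-fucono-1,5-lactone
Conditions: PhI(OAc)2, TEMPO (10 mol %), CH2Cl2, rt
Reagents that add atoms: none
Why: Oxoammonium (TEMPO) oxidation with the iodane as terminal oxidant should convert the lactol into the δ-lactone, no other oxidisable hydroxyl being present.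

Step 6
Reactants: 6 4-O-BOM-3-O-TBS-2-deoxy-L-fucono-1,5-lactone
Product: 7 open-chain Weinreb amide with free 5-OH
Conditions: MeNH(OMe)·HCl, AlMe3, CH2Cl2, 0 °C → rt
Reagents that add atoms: N,O-dimethylhydroxylamine hydrochloride, CNOC.Cl
Why: Weinreb aminolysis of the lactone by the dimethylaluminium amide should open the ring and expose O5–H as the only free hydroxyl.

Step 7
Reactants: 7 open-chain Weinreb amide with free 5-OH
Product: 8 5-O-TIPS Weinreb amide
Conditions: TIPSOTf, 2,6-lutidine, CH2Cl2, −78 → 0 °C
Reagents that add atoms: triisopropylsilyl trifluoromethanesulfonate, CC(C)[Si](OS(=O)(=O)C(F)(F)F)(C(C)C)C(C)C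
Why: Silylation with the silyl triflate and a hindered base is fast at low temperature, so it should outpace relactonisation of the δ-hydroxy amide and install a group more acid-stable than the O3 TBS ether.

Step 8
Reactants: 8 5-O-TIPS Weinreb amide
Product: 9 protected 2-deoxy-L-fucose aldehyde (3-O-TBS, 4-O-BOM, 5-O-TIPS)
Conditions: iBu2AlH, THF, −78 °C; aq. potassium sodium tartrate
Reagents that add atoms: none
Why: Hydride reduction of the Weinreb amide gives a chelated tetrahedral aluminium intermediate that collapses to the aldehyde only on work-up, so over-reduction should be avoided.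

Step 9
Reactants: 9 protected 2-deoxy-L-fucose aldehyde; 10 ethyl vinyl ether
Product: 12 1-ethoxyvinyl carbinol (C1 epimer mixture), via 1-ethoxyvinyllithium 11 (not isolated)
Conditions: 10, tBuLi, THF, −78 → 0 °C; then 9, −78 °C; aq. NH4Cl
Reagents that add atoms: none
Why: α-Lithiation of the vinyl ether gives a masked acetyl anion that adds 1,2 to the aldehyde, forming C1 as an epimer mixture under weak 1,3-induction, which is acceptable because C1 is equilibrated in step 11.

Step 10
Reactants: 12 1-ethoxyvinyl carbinol (C1 epimer mixture)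
Product: 13 C1,C3-dihydroxy methyl ketone (C1 epimer mixture)
Conditions: 1 M aq. HCl, THF–MeOH, 0 °C → rt
Reagents that add atoms: water, O
Why: Aqueous acid should hydrolyse the enol ether to the methyl ketone and solvolyse the secondary TBS ether, while the bulkier TIPS ether and the formaldehyde acetal are stable, so that only the C1/C3 diol is unveiled.

Step 11
Reactants: 13 C1,C3-dihydroxy methyl ketone (C1 epimer mixture)
Product: 15 cis-acetonide methyl ketone, via acetonide epimer mixture 14 (not isolated)
Conditions: Me2C(OMe)2, PPTS (cat.), CH2Cl2, rt; then evaporate, K2CO3, MeOH, rt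
Reagents that add atoms: 2,2-dimethoxypropane, COC(C)(C)OC
Why: Acid-catalysed transketalisation closes the 1,3-dioxane on both epimers and carbonate in methanol then epimerises the centre α to the ketone by enolisation, so thermodynamic control should set C1 as the cis-4,6-diequatorial (1,3-syn) isomer, the trans isomer being destabilised by a syn-axial contact with a ring methyl group or a twist-boat.

Step 12
Reactants: 15 cis-acetonide methyl ketone
Product: 16 O4 alcohol
Conditions: H2 (1 atm), Pd(OH)2/C, EtOAc, rt
Reagents that add atoms: none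
Why: Hydrogenolysis of the benzyl C–O bond gives a hemiacetal that loses formaldehyde to free O4–H, the ketone, acetonide and silyl ether being inert to these conditions.

Step 13
Reactants: 16 O4 alcohol; 17 myristic acid
Product: 18 O4 myristate methyl ketone
Conditions: DCC, DMAP, CH2Cl2, 0 °C → rt
Reagents that add atoms: none
Why: Steglich esterification (carbodiimide activation and acyl transfer through the acylpyridinium of DMAP) should acylate the only free hydroxyl, O4, without a base strong enough to disturb C1.

Step 14
Reactants: 18 O4 myristate methyl ketone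
Product: 20 bromomethyl ketone, via trimethylsilyl enol ether 19 (not isolated)
Conditions: LiN(SiMe3)2, THF, −78 °C; Me3SiCl; then NBS, −78 → 0 °C
Reagents that add atoms: N-bromosuccinimide, O=C1CCC(=O)N1Br
Why: Kinetic deprotonation by the hindered amide base should occur at the methyl group rather than at the ring methine C1 or the less acidic ester α-CH2, and bromination of the trapped silyl enol ether with NBS then gives the bromomethyl ketone regiospecifically.

Step 15
Reactants: 21 2-(oxazol-5-yl)acetic acid
Product: 23 2-(oxazol-5-yl)acetamide, via acyl imidazolide 22 (not isolated)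
Conditions: CDI, THF, rt; then aq. NH3, 0 °C → rt
Reagents that add atoms: ammonia, N
Why: Activation of the acid as its acyl imidazolide followed by ammonolysis should give the primary amide under conditions mild enough for the oxazole.

Step 16
Reactants: 20 bromomethyl ketone; 23 2-(oxazol-5-yl)acetamide
Product: 26 protected bis-oxazole, via O-alkyl imidate 24 (not isolated), via hydroxyoxazoline 25 (not isolated)
Conditions: 23 (3 equiv), AgSbF6 (1.2 equiv), 2,6-di-tert-butyl-4-methylpyridine (1.2 equiv), 4 Å molecular sieves, ClCH2CH2Cl, 70 °C, dark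
Reagents that add atoms: none
Why: AgSbF6 abstracts bromide from 20 as AgBr while the carbonyl oxygen of 23, the nucleophilic site of a neutral primary amide, attacks the CH2 carbon (bond O1–C5) to give imidate 24; its nitrogen then adds to the ketone (bond N3–C4) to give hydroxyoxazoline 25, and loss of water aromatises ring A. The closest known reaction is the Blümlein–Lewy oxazole synthesis from primary amides and α-bromoketones in its silver-promoted form. Ring A closes in a 5-exo-trig mode, the nitrogen attacking a carbonyl carbon whose oxygen stays outside the new ring. No stereocentre is created, since the hemiaminal carbon of 25 becomes sp2, and C1 next to the ketone should keep its configuration because the cis-dioxane is already the thermodynamic epimer. The step needs O- rather than N- or C-alkylation of 23, which gives the 2,4- and not the 2,5-pattern: the amide oxygen is the kinetic site under halophile activation, no base able to deprotonate the CH2 of 23 is present, and the weakly basic nitrogen of ring B is outcompeted by the excess amide. The hindered pyridine and the sieves take up the acid and water released, so that the acetonide, the TIPS ether and the ester should survive.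

Step 17
Reactants: 26 protected bis-oxazole
Product: 27 target
Conditions: 48% aq. HF, MeCN, 0 °C → rt
Reagents that add atoms: none
Why: Acidic fluoride cleaves the Si–O bond and the aqueous acid hydrolyses the dioxane in one operation without touching a stereocentre, and since no alkoxide is generated the O4 ester should not migrate to the freed O3 or O5 hydroxyls.

**Compound list**

1 | 3,4-di-O-acetyl-L-fucal (3,4-di-O-acetyl-1,5-anhydro-2,6-dideoxy-L-lyxo-hex-1-enitol) | C[C@H]1[C@@H](OC(C)=O)[C@@H](OC(C)=O)C=CO1 | starting material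
2 | L-fucal (1,5-anhydro-2,6-dideoxy-L-lyxo-hex-1-enitol) | C[C@H]1[C@@H](O)[C@@H](O)C=CO1 | intermediate
3 | 3-O-(tert-butyldimethylsilyl)-L-fucal, 4-OH free | C[C@H]1[C@@H](O)[C@@H](O[Si](C)(C)C(C)(C)C)C=CO1 | intermediate
4 | 4-O-(benzyloxymethyl)-3-O-(tert-butyldimethylsilyl)-L-fucal | C[C@H]1[C@@H](OCOCc2ccccc2)[C@@H](O[Si](C)(C)C(C)(C)C)C=CO1 | intermediate
5 | 4-O-(benzyloxymethyl)-3-O-(tert-butyldimethylsilyl)-2,6-dideoxy-L-lyxo-hexopyranose, anomer mixture | C[C@H]1[C@@H](OCOCc2ccccc2)[C@@H](O[Si](C)(C)C(C)(C)C)CC(O)O1 | intermediate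
6 | 4-O-(benzyloxymethyl)-3-O-(tert-butyldimethylsilyl)-2,6-dideoxy-L-lyxo-hexono-1,5-lactone | C[C@H]1[C@@H](OCOCc2ccccc2)[C@@H](O[Si](C)(C)C(C)(C)C)CC(=O)O1 | intermediate
7 | 4-O-(benzyloxymethyl)-3-O-(tert-butyldimethylsilyl)-2,6-dideoxy-N-methoxy-N-methyl-L-lyxo-hexonamide, 5-OH free | C[C@H](O)[C@@H](OCOCc1ccccc1)[C@@H](O[Si](C)(C)C(C)(C)C)CC(=O)N(C)OC | intermediate
8 | 5-O-(triisopropylsilyl) ether of 7 | C[C@H](O[Si](C(C)C)(C(C)C)C(C)C)[C@@H](OCOCc1ccccc1)[C@@H](O[Si](C)(C)C(C)(C)C)CC(=O)N(C)OC | intermediate
9 | 4-O-(benzyloxymethyl)-3-O-(tert-butyldimethylsilyl)-5-O-(triisopropylsilyl)-2,6-dideoxy-aldehydo-L-lyxo-hexose | C[C@H](O[Si](C(C)C)(C(C)C)C(C)C)[C@@H](OCOCc1ccccc1)[C@@H](O[Si](C)(C)C(C)(C)C)CC=O | intermediate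
10 | ethyl vinyl ether | CCOC=C | starting material
11 | 1-ethoxyvinyllithium | [Li]C(=C)OCC | intermediate
12 | 1-ethoxyvinyl carbinol CH2=C(OEt)–C1H(OH)–C2H2–C3H(OTBS)–C4H(OBOM)–C5H(OTIPS)–C6H3, L-lyxo at C3–C5, both C1 epimers | C[C@H](O[Si](C(C)C)(C(C)C)C(C)C)[C@@H](OCOCc1ccccc1)[C@@H](O[Si](C)(C)C(C)(C)C)CC(O)C(=C)OCC | intermediate
13 | dihydroxy methyl ketone CH3C(=O)–C1H(OH)–C2H2–C3H(OH)–C4H(OBOM)–C5H(OTIPS)–C6H3, L-lyxo at C3–C5, both C1 epimers | C[C@H](O[Si](C(C)C)(C(C)C)C(C)C)[C@@H](OCOCc1ccccc1)[C@@H](O)CC(O)C(C)=O | intermediate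
14 | 2,2-dimethyl-1,3-dioxane (acetonide of O1 and O3) of 13, cis and trans isomers at C1 | C[C@H](O[Si](C(C)C)(C(C)C)C(C)C)[C@@H](OCOCc1ccccc1)[C@@H]1CC(OC(C)(C)O1)C(C)=O | intermediate
15 | cis isomer of 14: acetyl group on C1 and the C4H(OBOM)–C5H(OTIPS)–CH3 side chain on C3 both equatorial on the dioxane, C1/C3 syn | C[C@H](O[Si](C(C)C)(C(C)C)C(C)C)[C@@H](OCOCc1ccccc1)[C@@H]1C[C@@H](OC(C)(C)O1)C(C)=O | intermediate
16 | 15 with the benzyloxymethyl group removed, 4-OH free | C[C@H](O[Si](C(C)C)(C(C)C)C(C)C)[C@@H](O)[C@@H]1C[C@@H](OC(C)(C)O1)C(C)=O | intermediate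
17 | myristic acid (tetradecanoic acid) | CCCCCCCCCCCCCC(=O)O | starting material
18 | O4 tetradecanoate of 16 | C[C@H](O[Si](C(C)C)(C(C)C)C(C)C)[C@@H](OC(=O)CCCCCCCCCCCCC)[C@@H]1C[C@@H](OC(C)(C)O1)C(C)=O | intermediate
19 | trimethylsilyl enol ether of 18, CH2=C(OSiMe3)– in place of acetyl | C[C@H](O[Si](C(C)C)(C(C)C)C(C)C)[C@@H](OC(=O)CCCCCCCCCCCCC)[C@@H]1C[C@@H](OC(C)(C)O1)C(=C)O[Si](C)(C)C | intermediate
20 | bromomethyl ketone: 18 with BrCH2C(=O)– in place of acetyl (C1/C3 cis-acetonide, O4 myristate, O5 TIPS ether) | C[C@H](O[Si](C(C)C)(C(C)C)C(C)C)[C@@H](OC(=O)CCCCCCCCCCCCC)[C@@H]1C[C@@H](OC(C)(C)O1)C(=O)CBr | intermediate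
21 | 2-(1,3-oxazol-5-yl)acetic acid | OC(=O)Cc1cnco1 | starting material
22 | 1-[2-(1,3-oxazol-5-yl)acetyl]imidazole | O=C(Cc1cnco1)n1ccnc1 | intermediate
23 | 2-(1,3-oxazol-5-yl)acetamide | NC(=O)Cc1cnco1 | intermediate
24 | O-alkyl imidate: 20 with CH2–O–C(=NH)–CH2–(oxazol-5-yl) in place of CH2Br | C[C@H](O[Si](C(C)C)(C(C)C)C(C)C)[C@@H](OC(=O)CCCCCCCCCCCCC)[C@@H]1C[C@@H](OC(C)(C)O1)C(=O)COC(=N)Cc1cnco1 | intermediate
25 | 4-hydroxy-4,5-dihydrooxazole: ring A before dehydration, with OH and chain C1 on C4 and the oxazol-5-ylmethyl group on C2 | C[C@H](O[Si](C(C)C)(C(C)C)C(C)C)[C@@H](OC(=O)CCCCCCCCCCCCC)[C@@H]1C[C@@H](OC(C)(C)O1)C2(O)COC(Cc3cnco3)=N2 | intermediate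
26 | protected target: 2-(oxazol-5-ylmethyl)oxazol-4-yl group on C1, C1/C3 cis-acetonide, O4 myristate, O5 TIPS ether | C[C@H](O[Si](C(C)C)(C(C)C)C(C)C)[C@@H](OC(=O)CCCCCCCCCCCCC)[C@@H]1C[C@@H](OC(C)(C)O1)c1coc(Cc2cnco2)n1 | intermediate
27 | (2S,3R,4S,6R)-2,4,6-trihydroxy-6-[2-(1,3-oxazol-5-ylmethyl)-1,3-oxazol-4-yl]hexan-3-yl tetradecanoate; in chain numbering 1R,3S,4R,5S | CCCCCCCCCCCCCC(=O)O[C@H]([C@H](C)O)[C@@H](O)C[C@@H](O)c1coc(Cc2cnco2)n1 | target

**Step count**

Total: 17 steps. Longest linear sequence: 16 steps (steps 1–14, 16, 17); step 15 is a one-step side branch.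

**Steps most likely to fail**

1. Step 16. The acid released when bromide is abstracted may open the dioxane or the silyl ether before ring closure, alkylation at the amide nitrogen or at the ring B nitrogen may compete with O-alkylation, and dehydration of the hydroxyoxazoline may stall under the buffered conditions. The fallback sets out from 20 and returns at 26. Bromide in 20 is displaced by the caesium carboxylate of acid 21 (Cs2CO3, DMF, rt) to give the keto ester F1. Heating F1 with NH4OAc in AcOH (Davidson oxazole synthesis: ammonia condenses with the ketone, the enamine nitrogen attacks the ester carbonyl, water is lost) should give the same 2,4-disubstituted ring A. Should the dioxane open under these conditions, it is re-closed with 2,2-dimethoxypropane and PPTS before step 17.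

2. Step 14. The ester may interfere with the enolate chemistry (competing deprotonation or bromination α to the ester carbonyl), and enolisation towards C1 or double bromination would erode the material. The fallback sets out from 15 and returns at 26, moving the acylation behind the ring closure. The ester-free ketone 15 is converted by the same enol silane and NBS sequence into the benzyloxymethyl bromomethyl ketone F2. F2 is condensed with 23 under the conditions of step 16 to give the benzyloxymethyl-protected bis-oxazole F3. Hydrogenolysis (H2, Pd(OH)2/C) gives the O4 alcohol F4, and Steglich acylation with 17 gives 26.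

3. Step 17. Prolonged exposure to aqueous acid may allow 1,2-migration of the myristoyl group to O3 or O5, and cleavage of the hindered TIPS ether may be incomplete. The fallback sets out from 26 and returns at 27, separating the two unmaskings. HF·pyridine buffered with pyridine in THF removes only the silyl group to give the O5 alcohol F5. The dioxane of F5 is then exchanged, not hydrolysed, with PPTS in methanol at rt to give 27.

**Further compounds**

F1 | step 16 | keto ester: 20 with CH2–O–C(=O)–CH2–(oxazol-5-yl) in place of CH2Br | C[C@H](O[Si](C(C)C)(C(C)C)C(C)C)[C@@H](OC(=O)CCCCCCCCCCCCC)[C@@H]1C[C@@H](OC(C)(C)O1)C(=O)COC(=O)Cc1cnco1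
F2 | step 14 | benzyloxymethyl bromomethyl ketone: 15 with BrCH2C(=O)– in place of acetyl | C[C@H](O[Si](C(C)C)(C(C)C)C(C)C)[C@@H](OCOCc1ccccc1)[C@@H]1C[C@@H](OC(C)(C)O1)C(=O)CBr
F3 | step 14 | benzyloxymethyl-protected bis-oxazole: 26 with O4 benzyloxymethyl in place of myristate | C[C@H](O[Si](C(C)C)(C(C)C)C(C)C)[C@@H](OCOCc1ccccc1)[C@@H]1C[C@@H](OC(C)(C)O1)c1coc(Cc2cnco2)n1
F4 | step 14 | O4 alcohol bis-oxazole: 26 without the myristoyl group | C[C@H](O[Si](C(C)C)(C(C)C)C(C)C)[C@@H](O)[C@@H]1C[C@@H](OC(C)(C)O1)c1coc(Cc2cnco2)n1
F5 | step 17 | O5 alcohol: 26 without the TIPS group, acetonide intact | C[C@H](O)[C@@H](OC(=O)CCCCCCCCCCCCC)[C@@H]1C[C@@H](OC(C)(C)O1)c1coc(Cc2cnco2)n1
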